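**Plan**

- Ring numbering used throughout: C1 = oxirane carbon bearing CH2OBz, C2 = C–OMe, C3 = C–OBz, C4=C5 = ring alkene, C6 = oxirane CH.
- Retrosynthesis cuts only C–O bonds: the two benzoate C–O bonds (the one at C3 with inversion), the O–CH3 bond, the two oxirane C–O bonds at C1 and C6, and last the C2–O and C3–O bonds. This leads back to an intact arene, so all seven skeletal carbons (C1–C6 and the CH2 on C1) come from methyl benzoate.
- Enabling feature: the cyclohexene ring has its carbon branch on C1, vicinal oxygens on C2 and C3, and C4=C5 plus the C1–C6 oxirane at the oxidation level of a 1,3-diene. It is a benzoate ring oxidised at its ortho and meta carbons, the footprint of an arene cis-2,3-dihydrodiol.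
- Forward order: the carbocycle arises first, by dioxygenase dearomatisation of the flat ring of methyl benzoate to the C2,C3-dioxygenated cyclohexadiene. The ester is then reduced, the oxirane is placed on C1=C6 by hydroxyl-directed epoxidation, C2–OH is methylated, and both benzoates are introduced last.
- Stereochemistry: C2 (S) comes directly from the enzyme; C1 and C6 follow from oxygen delivery syn to the C2 hydroxyl; C3 is the enzyme-set centre, inverted in the final Mitsunobu step (cis-diol to trans-2,3 pattern).

Key step: step 1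

Assumption: the recombinant whole-cell catalyst of step 1 (toluene dioxygenase expressed in E. coli) is treated as a catalyst, not a starting material; the two hydrogen atoms it adds come from cellular NADH, which the living cells regenerate from the glucose feed.

**Route**

Step 1
Reactants: 1 methyl benzoate
Product: 2 methyl (5S,6R)-5,6-dihydroxycyclohexa-1,3-diene-1-carboxylate
Conditions: E. coli JM109 (pDTG601A) whole cells (toluene dioxygenase), IPTG induction, glucose feed, air, pH 6.8, 30–35 °C; EtOAc extraction
Reagents that add atoms: dioxygen, O=O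
Why: The Rieske non-haem iron centre of toluene dioxygenase binds O2, takes two electrons from NADH through its reductase and ferredoxin, and delivers both oxygen atoms to one face of the ortho,meta π bond of the arene, so that the ring leaves the active site as a cis-diol on a cyclohexa-1,3-diene. The closest known reaction type is the toluene-dioxygenase cis-dihydroxylation of monosubstituted benzenes, which includes the lower alkyl benzoates. No ring is closed here: the existing benzene ring becomes the six-membered carbocycle of the target, with C2 and C3 oxygenated and C1=C6 and C4=C5 left as the diene that later carries the oxirane and the ring alkene. Both new stereocentres (5S,6R, which are C3 and C2 of the target) are set by the enzyme pocket, which exposes a single face of the ortho,meta bond; C2 is kept to the end and C3 is inverted in step 8. The step needs ortho,meta regioselectivity, attack on one enantiotopic face and no reaction at the ester, and all three should follow from the way the enzyme binds a benzene ring with one small substituent.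

Step 2
Reactants: 2 methyl (5S,6R)-5,6-dihydroxycyclohexa-1,3-diene-1-carboxylate
Product: 3 methyl (5S,6R)-5-[(tert-butyldimethylsilyl)oxy]-6-hydroxycyclohexa-1,3-diene-1-carboxylate
Conditions: TBSCl (1.05 equiv), imidazole, DMF, −20 °C → 0 °C
Reagents that add atoms: tert-butyldimethylsilyl chloride, CC(C)(C)[Si](C)(C)Cl
Why: Regioselective silyl ether formation should take the distal C5 hydroxyl, because the C6 hydroxyl is flanked by the ester-bearing sp2 carbon and hydrogen-bonded to the ester carbonyl, as in the distal silylation of arene cis-dihydrodiols; no stereocentre is touched.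

Step 3
Reactants: 3 methyl (5S,6R)-5-[(tert-butyldimethylsilyl)oxy]-6-hydroxycyclohexa-1,3-diene-1-carboxylate
Product: 4 (1R,6S)-6-[(tert-butyldimethylsilyl)oxy]-2-(hydroxymethyl)cyclohexa-2,4-dien-1-ol
Conditions: DIBAL-H (3.5 equiv), CH2Cl2, −78 °C → −20 °C; Rochelle salt work-up
Reagents that add atoms: none
Why: DIBAL-H 1,2-reduction of the conjugated ester gives the allylic alcohol and should leave the diene and the silyl ether untouched, the free hydroxyl only consuming one hydride equivalent.

Step 4
Reactants: 4 (1R,6S)-6-[(tert-butyldimethylsilyl)oxy]-2-(hydroxymethyl)cyclohexa-2,4-dien-1-ol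
Product: 5 (1S,2S,3S,6R)-3-[(tert-butyldimethylsilyl)oxy]-1-(hydroxymethyl)-7-oxabicyclo[4.1.0]hept-4-en-2-ol
Conditions: VO(acac)2 (5 mol%), t-BuOOH (1.2 equiv, decane), CH2Cl2, 0 °C
Reagents that add atoms: tert-butyl hydroperoxide, CC(C)(C)OO
Why: Vanadium-catalysed hydroxyl-directed epoxidation of an allylic alcohol should deliver oxygen from the vanadate ester of the ring hydroxyl to the adjacent trisubstituted C1=C6 bond on the hydroxyl face, which sets C1 and C6 cis to the C2 oxygen, while C4=C5, which has no free allylic hydroxyl, is left.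

Step 5
Reactants: 5 (1S,2S,3S,6R)-3-[(tert-butyldimethylsilyl)oxy]-1-(hydroxymethyl)-7-oxabicyclo[4.1.0]hept-4-en-2-ol
Product: 6 (1S,2S,3S,6R)-3-[(tert-butyldimethylsilyl)oxy]-1-{[(tert-butyldimethylsilyl)oxy]methyl}-7-oxabicyclo[4.1.0]hept-4-en-2-ol
Conditions: TBSCl (1.1 equiv), imidazole, CH2Cl2, 0 °C
Reagents that add atoms: tert-butyldimethylsilyl chloride, CC(C)(C)[Si](C)(C)Cl
Why: Silyl ether formation should be selective for the primary hydroxyl over the secondary one, which sits between the quaternary oxirane carbon and the OTBS-bearing carbon.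

Step 6
Reactants: 6 (1S,2S,3S,6R)-3-[(tert-butyldimethylsilyl)oxy]-1-{[(tert-butyldimethylsilyl)oxy]methyl}-7-oxabicyclo[4.1.0]hept-4-en-2-ol
Product: 7 tert-butyl{[(1R,2S,3S,6R)-3-[(tert-butyldimethylsilyl)oxy]-2-methoxy-7-oxabicyclo[4.1.0]hept-4-en-1-yl]methoxy}dimethylsilane
Conditions: MeI (20 equiv), Ag2O (5 equiv), 4 Å MS, MeCN, 40 °C, dark
Reagents that add atoms: iodomethane, CI
Why: Purdie methylation alkylates the remaining hydroxyl without a free alkoxide, so neither silyl migration from the cis-neighbouring OTBS nor oxirane opening is expected (oxiranes of anhydro sugars tolerate these conditions), and C2 keeps its configuration because only the O–H bond reacts.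

Step 7
Reactants: 7 tert-butyl{[(1R,2S,3S,6R)-3-[(tert-butyldimethylsilyl)oxy]-2-methoxy-7-oxabicyclo[4.1.0]hept-4-en-1-yl]methoxy}dimethylsilane
Product: 8 (1R,2S,3S,6R)-1-(hydroxymethyl)-2-methoxy-7-oxabicyclo[4.1.0]hept-4-en-3-ol
Conditions: TBAF (3 equiv), AcOH (3 equiv), THF, 0 °C → rt
Reagents that add atoms: none
Why: Fluoride-induced desilylation should free both hydroxyls, with acetic acid as buffer so that no free alkoxide can start a Payne rearrangement of the epoxy alcohol.

Step 8
Reactants: 8 (1R,2S,3S,6R)-1-(hydroxymethyl)-2-methoxy-7-oxabicyclo[4.1.0]hept-4-en-3-ol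
Product: 9 [(1R,2S,3R,6R)-3-(benzoyloxy)-2-methoxy-7-oxabicyclo[4.1.0]hept-4-en-1-yl]methyl benzoate
Conditions: PhCO2H (3 equiv), PPh3 (3 equiv), DIAD (3 equiv), toluene, 0 °C → rt
Reagents that add atoms: benzoic acid, OC(=O)c1ccccc1
Why: In this double Mitsunobu esterification the primary alkoxyphosphonium should be displaced at CH2 and the allylic secondary one at C3 by benzoate in an SN2 step with inversion (3S to 3R), which turns the cis-2,3 arrangement left by the dioxygenase into the trans arrangement of the target.

**Compound list**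

1 | methyl benzoate | COC(=O)c1ccccc1 | starting material
2 | methyl (5S,6R)-5,6-dihydroxycyclohexa-1,3-diene-1-carboxylate | COC(=O)C1=CC=C[C@H](O)[C@@H]1O | intermediate
3 | methyl (5S,6R)-5-[(tert-butyldimethylsilyl)oxy]-6-hydroxycyclohexa-1,3-diene-1-carboxylate | COC(=O)C1=CC=C[C@H](O[Si](C)(C)C(C)(C)C)[C@@H]1O | intermediate
4 | (1R,6S)-6-[(tert-butyldimethylsilyl)oxy]-2-(hydroxymethyl)cyclohexa-2,4-dien-1-ol | OCC1=CC=C[C@H](O[Si](C)(C)C(C)(C)C)[C@@H]1O | intermediate
5 | (1S,2S,3S,6R)-3-[(tert-butyldimethylsilyl)oxy]-1-(hydroxymethyl)-7-oxabicyclo[4.1.0]hept-4-en-2-ol | O[C@H]1[C@@H](O[Si](C)(C)C(C)(C)C)C=C[C@H]2O[C@]21CO | intermediate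
6 | (1S,2S,3S,6R)-3-[(tert-butyldimethylsilyl)oxy]-1-{[(tert-butyldimethylsilyl)oxy]methyl}-7-oxabicyclo[4.1.0]hept-4-en-2-ol | O[C@H]1[C@@H](O[Si](C)(C)C(C)(C)C)C=C[C@H]2O[C@]21CO[Si](C)(C)C(C)(C)C | intermediate
7 | tert-butyl{[(1R,2S,3S,6R)-3-[(tert-butyldimethylsilyl)oxy]-2-methoxy-7-oxabicyclo[4.1.0]hept-4-en-1-yl]methoxy}dimethylsilane | CO[C@H]1[C@@H](O[Si](C)(C)C(C)(C)C)C=C[C@H]2O[C@]21CO[Si](C)(C)C(C)(C)C | intermediate
8 | (1R,2S,3S,6R)-1-(hydroxymethyl)-2-methoxy-7-oxabicyclo[4.1.0]hept-4-en-3-ol | CO[C@H]1[C@@H](O)C=C[C@H]2O[C@]21CO | intermediate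
9 | [(1R,2S,3R,6R)-3-(benzoyloxy)-2-methoxy-7-oxabicyclo[4.1.0]hept-4-en-1-yl]methyl benzoate | CO[C@H]1[C@H](OC(=O)c2ccccc2)C=C[C@H]2O[C@]21COC(=O)c1ccccc1 | target

**Totals and risks**

Total step count: 8. Longest linear sequence: 8 steps (1 to 9).

Steps most likely to fail:

1. Step 8. What may go wrong: benzoate attack in the SN2′ sense at C5 instead of C3; acyl transfer through an acyloxyphosphonium with retention at C3; acid-promoted opening of the vinyl oxirane; slow substitution at the neopentyl-type primary carbon. Fallback: the two esters are made one at a time and the inversion is done on a sulfonate instead of a phosphonium. From 8, benzoyl chloride with 2,4,6-collidine in CH2Cl2 at −40 °C should acylate only the primary hydroxyl to give [(1R,2S,3S,6R)-3-hydroxy-2-methoxy-7-oxabicyclo[4.1.0]hept-4-en-1-yl]methyl benzoate F1. Mesylation (MsCl, Et3N, CH2Cl2, −20 °C) should give the allylic mesylate [(1R,2S,3S,6R)-3-(methanesulfonyloxy)-2-methoxy-7-oxabicyclo[4.1.0]hept-4-en-1-yl]methyl benzoate F2. SN2 displacement with cesium benzoate and 18-crown-6 in toluene at 50 °C should invert C3 and return to the route at 9.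

2. Step 6. What may go wrong: very slow alkylation of the hydroxyl wedged between the quaternary oxirane carbon and the cis-OTBS carbon, and silver-assisted opening of the oxirane on prolonged heating. Fallback: the methyl ether is installed before the oxirane exists and the oxirane is then set under catalyst control rather than hydroxyl direction. From 3, MeI/Ag2O on the unhindered allylic hydroxyl should give methyl (5S,6R)-5-[(tert-butyldimethylsilyl)oxy]-6-methoxycyclohexa-1,3-diene-1-carboxylate F3. DIBAL-H reduction should give [(5S,6R)-5-[(tert-butyldimethylsilyl)oxy]-6-methoxycyclohexa-1,3-dien-1-yl]methanol F4. Sharpless asymmetric epoxidation of this primary allylic alcohol (Ti(OiPr)4, D-(−)-diisopropyl tartrate, t-BuOOH, 4 Å MS, CH2Cl2, −20 °C; this tartrate enantiomer is the one whose face rule places oxygen on the methoxy-bearing face) should give [(1R,2S,3S,6R)-3-[(tert-butyldimethylsilyl)oxy]-2-methoxy-7-oxabicyclo[4.1.0]hept-4-en-1-yl]methanol F5. TBAF/AcOH then returns to the route at 8.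

3. Step 4. What may go wrong: Lewis-acid-induced dehydration and rearomatisation of the electron-rich dienediol, over-oxidation at C4=C5, and erosion of facial selectivity if the primary hydroxyl alone directs. Fallback: the primary hydroxyl is masked first and the oxygen is delivered by hydrogen-bond direction from the single remaining hydroxyl. From 4, TBSCl/imidazole at 0 °C should give (1R,6S)-6-[(tert-butyldimethylsilyl)oxy]-2-{[(tert-butyldimethylsilyl)oxy]methyl}cyclohexa-2,4-dien-1-ol F6. Buffered peracid epoxidation (m-CPBA, NaHCO3, CH2Cl2, 0 °C; Henbest direction by the free allylic hydroxyl onto the more nucleophilic trisubstituted alkene) should give the syn oxirane and return to the route at 6.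

**Further compounds**

F1 | step 8 | [(1R,2S,3S,6R)-3-hydroxy-2-methoxy-7-oxabicyclo[4.1.0]hept-4-en-1-yl]methyl benzoate | CO[C@H]1[C@@H](O)C=C[C@H]2O[C@]21COC(=O)c1ccccc1
F2 | step 8 | [(1R,2S,3S,6R)-3-(methanesulfonyloxy)-2-methoxy-7-oxabicyclo[4.1.0]hept-4-en-1-yl]methyl benzoate | CO[C@H]1[C@@H](OS(C)(=O)=O)C=C[C@H]2O[C@]21COC(=O)c1ccccc1
F3 | step 6 | methyl (5S,6R)-5-[(tert-butyldimethylsilyl)oxy]-6-methoxycyclohexa-1,3-diene-1-carboxylate | COC(=O)C1=CC=C[C@H](O[Si](C)(C)C(C)(C)C)[C@@H]1OC
F4 | step 6 | [(5S,6R)-5-[(tert-butyldimethylsilyl)oxy]-6-methoxycyclohexa-1,3-dien-1-yl]methanol | OCC1=CC=C[C@H](O[Si](C)(C)C(C)(C)C)[C@@H]1OC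
F5 | step 6 | [(1R,2S,3S,6R)-3-[(tert-butyldimethylsilyl)oxy]-2-methoxy-7-oxabicyclo[4.1.0]hept-4-en-1-yl]methanol | CO[C@H]1[C@@H](O[Si](C)(C)C(C)(C)C)C=C[C@H]2O[C@]21CO
F6 | step 4 | (1R,6S)-6-[(tert-butyldimethylsilyl)oxy]-2-{[(tert-butyldimethylsilyl)oxy]methyl}cyclohexa-2,4-dien-1-ol | CC(C)(C)[Si](C)(C)OCC1=CC=C[C@H](O[Si](C)(C)C(C)(C)C)[C@@H]1O
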